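**Retrosynthetic overview**
- The target, (6R,6'R)-ε,ε-carotene, is disconnected to all-E-lycopene: both ε-rings and both stereocentres come from one enzymatic double cationic cyclisation of the two acyclic end groups (an isomerisation, no atoms added).
- Lycopene is disconnected to two C15 triphenylphosphonium salts and the C10 dialdehyde (double Wittig, forming C11=C12 and C11'=C12').
- The C15 salt comes from vinyl-ψ-ionol, and that from pseudoionone and vinylmagnesium bromide.
- Ring order: no ring exists until the last step; ring A (C1–C6) closes first (monocyclic δ-carotene stage), ring B (C1'–C6') second, in the same operation.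

Assumption: commercial pseudoionone (a 5E/5Z mixture) is fractionally distilled to the (3E,5E) isomer, and the recombinant cyclase is prepared by standard expression in E. coli and counted as a catalyst, not as a step. Carotenoid numbering is used for positions.

**Step 1**
Reactants: 1 (3E,5E)-pseudoionone
Product: 2 (±)-(4E,6E)-3,7,11-trimethyldodeca-1,4,6,10-tetraen-3-ol (vinyl-ψ-ionol)
Conditions: CH2=CHMgBr (1.2 equiv), THF, −20 → 0 °C; then sat. aq. NH4Cl
Reagents that add atoms: vinylmagnesium bromide, C=C[Mg]Br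
Why: Grignard 1,2-addition to the dienone carbonyl (no copper, so no conjugate addition); the new carbinol centre is racemic and is erased in step 2.

**Step 2**
Reactants: 2 (±)-vinyl-ψ-ionol
Product: 3 [(2E,4E,6E)-3,7,11-trimethyldodeca-2,4,6,10-tetraen-1-yl]triphenylphosphonium bromide
Conditions: PPh3·HBr (1.05 equiv), MeOH, 0 °C → rt, dark; crystallise (EtOAc/MeCN) to upgrade 2E
Reagents that add atoms: triphenylphosphine hydrobromide, [Br-].[PH+](c1ccccc1)(c1ccccc1)c1ccccc1
Why: SN1 substitution with allylic transposition, in which acid ionises the tertiary bis-allylic alcohol and PPh3 traps the delocalised cation at the unhindered primary terminus to give the conjugated, mainly 2E salt (the standard vinyl carbinol → Wittig salt reaction of carotenoid chemistry).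

**Step 3**
Reactants: 3 C15 phosphonium bromide (2.2 equiv); 4 (2E,4E,6E)-2,7-dimethylocta-2,4,6-trienedial
Product: 8 all-E-lycopene, via C15 ylide 5 (not isolated), via apo-12'-lycopenal 6 (not isolated), via 11Z-lycopene 7 (not isolated)
Conditions: NaOMe (2.3 equiv), MeOH/CH2Cl2, 0 °C → rt, Ar, dark; then swap to heptane, reflux 2 h, crystallise
Reagents that add atoms: none
Why: double Wittig olefination of the dialdehyde by the allylic ylide; the new 11,12 bonds form as E/Z mixtures, but the 11Z bond is a hindered cis bond (clash with the C13 methyl) and isomerises thermally to all-E, which crystallises.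

**Step 4**
Reactants: 8 all-E-lycopene
Product: 10 (6R,6'R)-ε,ε-carotene, via δ-carotene 9 (not isolated)
Conditions: recombinant Lactuca sativa lycopene ε-cyclase (EC 5.5.1.18, E. coli membrane fraction), 8 in phosphatidylcholine liposomes, FAD (cat.), NADPH (cat.), Tris–HCl buffer pH 7.0, 30 °C, N2, dark, 16 h; hexane extraction, chromatography on deactivated alumina
Reagents that add atoms: none
Why: Proposed new method: cell-free preparative use of an enzyme activity known to close both ε-rings of lycopene inside engineered cells; the enzyme protonates the isolated C1=C2 bond at C2, C6 of the folded end group attacks the C1 cation, and an active-site base removes H-4 to give the C4=C5 ring alkene (ε, not the conjugated β isomer), the chiral pocket fixing 6R at each end in turn (ring A, then ring B), with reduced FAD as a non-consumed cofactor, and the conjugated polyene is left untouched because only the terminal alkene sits at the acid site; closest known reaction types are the in-cell conversion by the same enzyme, liposome assays of the related lycopene β-cyclases with reduced flavin, and the acid-induced pseudoionone → α-ionone cyclisation.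

**Compound list**
1 | (3E,5E)-pseudoionone, (3E,5E)-6,10-dimethylundeca-3,5,9-trien-2-one | CC(C)=CCC/C(C)=C/C=C/C(C)=O | starting material
2 | (±)-(4E,6E)-3,7,11-trimethyldodeca-1,4,6,10-tetraen-3-ol (vinyl-ψ-ionol, racemic at C3) | CC(C)=CCC/C(C)=C/C=C/C(C)(O)C=C | intermediate
3 | [(2E,4E,6E)-3,7,11-trimethyldodeca-2,4,6,10-tetraen-1-yl]triphenylphosphonium bromide | CC(C)=CCC/C(C)=C/C=C/C(C)=C/C[P+](c1ccccc1)(c1ccccc1)c1ccccc1.[Br-] | intermediate
4 | (2E,4E,6E)-2,7-dimethylocta-2,4,6-trienedial (C10 dialdehyde) | O=C/C(C)=C/C=C/C=C(C)/C=O | starting material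
5 | C15 ylide, [(2E,4E,6E)-3,7,11-trimethyldodeca-2,4,6,10-tetraen-1-ylidene]triphenylphosphorane | CC(C)=CCC/C(C)=C/C=C/C(C)=C/C=P(c1ccccc1)(c1ccccc1)c1ccccc1 | intermediate (not isolated)
6 | apo-12'-lycopenal, C25 mono-olefination aldehyde (all-E isomer shown; the 11Z isomer reacts alike) | CC(C)=CCC/C(C)=C/C=C/C(C)=C/C=C/C(C)=C/C=C/C=C(C)/C=O | intermediate (not isolated)
7 | (11Z)-lycopene (main Z isomer of the crude Wittig product; the 11Z,11'Z isomer behaves alike) | CC(C)=CCC/C(C)=C/C=C/C(C)=C/C=C\C(C)=C\C=C\C=C(C)\C=C\C=C(C)\C=C\C=C(C)\CCC=C(C)C | intermediate (not isolated)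
8 | all-E-lycopene (ψ,ψ-carotene) | CC(C)=CCC/C(C)=C/C=C/C(C)=C/C=C/C(C)=C/C=C/C=C(C)/C=C/C=C(C)/C=C/C=C(C)/CCC=C(C)C | intermediate
9 | δ-carotene, (6R)-ε,ψ-carotene | CC1=CCCC(C)(C)[C@H]1/C=C/C(C)=C/C=C/C(C)=C/C=C/C=C(C)/C=C/C=C(C)/C=C/C=C(C)/CCC=C(C)C | intermediate (not isolated)
10 | (6R,6'R)-ε,ε-carotene (CNP0241650.1) | CC1=CCCC(C)(C)[C@H]1/C=C/C(C)=C/C=C/C(C)=C/C=C/C=C(C)/C=C/C=C(C)/C=C/[C@H]1C(C)=CCCC1(C)C | target

**Totals**
Total step count: 4. Longest linear sequence: 4 (1 → 2 → 3 → 8 → 10).

**Steps most likely to fail, with fallbacks**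

Step 4 (highest risk: delivering insoluble lycopene to a membrane enzyme, stalling at monocyclic 9, milligram scale). The fallback sets out from 1 and comes back to the route at 10; it makes the rings before the chain is assembled. Compound 1 is cyclised with 85% H3PO4 at rt to (±)-α-ionone F1. F1 is resolved by preparative chiral SFC on an amylose tris(3,5-dimethylphenylcarbamate) phase to (R)-α-ionone F2. CH2=CHMgBr in THF converts F2 into (6R)-vinyl-α-ionol F3 (both carbinol epimers, irrelevant). PPh3·HBr in MeOH gives the (6R)-C15 phosphonium bromide F4. Double Wittig of F4 (2.2 equiv) with 4 (NaOMe, MeOH/CH2Cl2, then heptane reflux) gives 10. C6–H is not acidic under these conditions, so the stereocentre is kept.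

Step 3 (stalling at mono-aldehyde 6, Z isomers, air and light sensitivity). The fallback sets out from 3 and comes back at 8; it makes the central C15=C15' bond last. Salt 3 is olefinated once with (E)-4,4-dimethoxy-2-methylbut-2-enal (NaOMe, MeOH) to ψ-retinal dimethyl acetal F5. Dilute H2SO4 in acetone/H2O hydrolyses F5 to ψ-retinal F6. F6 is reductively dimerised by McMurry coupling with low-valent titanium (TiCl4, Zn, pyridine, THF, reflux) and then isomerised in refluxing heptane to 8.

Step 2 (acid-induced cyclisation or oligomerisation of the polyene carbinol, poor 2E/2Z ratio). The fallback sets out from 1 and comes back at 3; it avoids any cationic step. Horner–Wadsworth–Emmons reaction of 1 with triethyl phosphonoacetate (NaH, THF) gives ethyl ester F7 (2E major, 2Z removed by chromatography). i-Bu2AlH (CH2Cl2, −78 °C) gives allylic alcohol F8. PBr3 (Et2O, −20 °C) gives allylic bromide F9. PPh3 (toluene, rt) gives 3.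

**Further compounds**
F1 | step 4 | (±)-α-ionone, (E)-4-(2,6,6-trimethylcyclohex-2-en-1-yl)but-3-en-2-one, racemic | CC1=CCCC(C)(C)C1/C=C/C(C)=O
F2 | step 4 | (R)-α-ionone, (E)-4-[(1R)-2,6,6-trimethylcyclohex-2-en-1-yl]but-3-en-2-one | CC1=CCCC(C)(C)[C@H]1/C=C/C(C)=O
F3 | step 4 | (6R)-vinyl-α-ionol, (4E)-3-methyl-5-[(1R)-2,6,6-trimethylcyclohex-2-en-1-yl]penta-1,4-dien-3-ol (both carbinol epimers) | CC1=CCCC(C)(C)[C@H]1/C=C/C(C)(O)C=C
F4 | step 4 | [(2E,4E)-3-methyl-5-[(1R)-2,6,6-trimethylcyclohex-2-en-1-yl]penta-2,4-dien-1-yl]triphenylphosphonium bromide | CC1=CCCC(C)(C)[C@H]1/C=C/C(C)=C/C[P+](c1ccccc1)(c1ccccc1)c1ccccc1.[Br-]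
F5 | step 3 | ψ-retinal dimethyl acetal, (2E,4E,6E,8E,10E)-1,1-dimethoxy-3,7,11,15-tetramethylhexadeca-2,4,6,8,10,14-hexaene | CC(C)=CCC/C(C)=C/C=C/C(C)=C/C=C/C(C)=C/C(OC)OC
F6 | step 3 | ψ-retinal, (2E,4E,6E,8E,10E)-3,7,11,15-tetramethylhexadeca-2,4,6,8,10,14-hexaenal | CC(C)=CCC/C(C)=C/C=C/C(C)=C/C=C/C(C)=C/C=O
F7 | step 2 | ethyl (2E,4E,6E)-3,7,11-trimethyldodeca-2,4,6,10-tetraenoate | CC(C)=CCC/C(C)=C/C=C/C(C)=C/C(=O)OCC
F8 | step 2 | (2E,4E,6E)-3,7,11-trimethyldodeca-2,4,6,10-tetraen-1-ol | CC(C)=CCC/C(C)=C/C=C/C(C)=C/CO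
F9 | step 2 | (2E,4E,6E)-1-bromo-3,7,11-trimethyldodeca-2,4,6,10-tetraene | CC(C)=CCC/C(C)=C/C=C/C(C)=C/CBr
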